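Slow as the runs grow towards their end, you need no rate to tell which hand the product takes.

| flask | left-handed substrate | right-handed substrate | reagent | free catalyst | remark | time |
|---|---|---|---|---|---|---|
| elm | 20 mM | 20 mM | 60 mM | 20 µM | run made earlier |  |
| oak | 20 mM | 20 mM | 60 mM | 30 µM | run made earlier |  |
| ash | 10 mM | 10 mM | 60 mM | 40 µM | run made earlier |  |
| flask | 20 mM | 20 mM | 60.0 mM | 40 µM |  | 80 min |

| run | time / min | left-handed substrate / % | right-handed substrate / % | left-handed product / % |
|---|---|---|---|---|
| elm | 5.00 | 42.7 | 43.8 | 6.2 |
| elm | 12.0 | 40.1 | 41.2 | 13.2 |
| elm | 30.0 | 36.8 | 36.9 | 16.8 |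
| elm | 60.0 | 35.3 | 36.6 | 19.3 |
| oak | 15.0 | 36.5 | 36.1 | 17.0 |
| oak | 30.0 | 33.3 | 34.9 | 23.3 |
| oak | 50.0 | 31.8 | 30.1 | 25.6 |
| oak | 60.0 | 30.2 | 30.2 | 25.5 |
| ash | 8.00 | 36.5 | 36.7 | 18.6 |
| ash | 25.0 | 28.2 | 27.7 | 27.7 |
| ash | 40.0 | 25.1 | 25.5 | 30.7 |
| ash | 60.0 | 24.9 | 24.5 | 33.4 |

(readings scatter by 1 percentage point)

- free catalyst is single-handed; left-handed substrate and right-handed substrate are mirror images of each other, charged as a racemate, each of them at the stated concentration
- the numbers in the tables scatter by 1 percentage point (one standard deviation)
- an excess is below zero if the other one leads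

1. part of the left-handed substrate and right-handed substrate charged together that has reacted at 80 min
2. excess of left-handed product over right-handed product in the product at 80 min
3. excess of right-handed substrate over left-handed substrate among what is left of the two at 80 min

In ash at 60.0 min the left-handed product reads 33.4%, above the 25.1% of the charge lost as left-handed substrate, while the two substrates read level at 24.9% and 24.5%. So right-handed substrate is feeding the left-handed side, which is a dynamic kinetic resolution. With the substrates level, the catalyst chooses between the hands at the same odds however far a run has gone. Pooling the last readings of elm, oak and ash gives 0.661 for the left share, the fraction of what has reacted that stands as left-handed product, with 0.5 as the zero of its scale. It is a reading and carries their scatter. For the flask at 80 min you therefore reckon a product excess of 32.2% and a substrate excess of zero, and you leave the part reacted open.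

The forecast gives 48% reacted, a product excess of 32% and a substrate excess of 0.5%, holding that “both enantiomers converge mainly on left-handed product”.

The flask gives 48.3% reacted, a product excess of 31.5% and a substrate excess of 0.0128%.

    reagent + free catalyst + left-handed substrate → free catalyst + left-handed product (k = 572 L² mol⁻² s⁻¹)
    reagent + free catalyst + right-handed substrate → free catalyst + right-handed product (k = 293 L² mol⁻² s⁻¹)
    left-handed substrate ⇌ right-handed substrate (k = 0.00811 s⁻¹)
    2 reagent → self-condensation product (k = 0.00523 L mol⁻¹ s⁻¹)
    free catalyst → spent catalyst (k = 7.40 × 10⁻⁴ s⁻¹)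
    reagent ⇌ dormant form (K = 0.206, k = 7.97 × 10⁻⁴ s⁻¹)

The two substrates relax into each other with a half-life of 0.712 min, short against 80 min. The left share times the 48.3% reacted gives 31.9% of the charge as left-handed product, and the flask holds 31.8%. A neighbouring flask, charged with 100 mM of reagent and otherwise the same, has reacted further, to 62.8%. There the same left share gives 41.5% left-handed product and an excess of 32.2%, and that neighbouring flask holds 41.2% and shows an excess of 31.0%.

(All runs were computed from invented constants, and the scatter is random.)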